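**Retrosynthetic overview**

- Ring A is unmasked last (dioxolane hydrolysis, then hydrogenolysis of two benzyl ethers and the benzyl ester). Both benzene rings are bought; the only ring made is the pyranone of ring B, closed by enol-lactonisation of a 2-(2-oxoheptyl)benzoic acid that comes from C4-hexanoylation and deallylative decarboxylation of a diallyl homophthalate.
- The homophthalate comes from insertion of a ring B aryne into a C–C bond of diallyl malonate. The strategy rests on this feature: C4a and C8a of the isocoumarin (ring B) are adjacent ring carbons carrying the C4 methylene carbon and the C1 carboxyl carbon, and the C8 aryloxy oxygen next to C8a polarises an aryne spanning C4a–C8a so that the malonate carbon bonds to C4a and the ester carbonyl to C8a.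
- The ortho-silylaryl triflate comes from an ortho-bromophenol (O-silylation, bromine–lithium exchange with retro-Brook shift, triflation). The diaryl ether C8–O bond is made by SNAr of the ring A phenol on 2-bromo-6-fluoro-4-methoxybenzaldehyde, whose formyl group is then converted into the C8a oxygen by Dakin oxidation.
- The 2-oxoheptyl chain of ring A enters as a 2-methyleneheptyl group by aromatic Claisen rearrangement, which also frees the C5 phenol. It is cleaved to the ketone and ketalised only after the ether bond is made. The ring A phenol derives from 5-bromo-2,4-dihydroxybenzoic acid.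

Key step: step 12

**Remarks on the chemistry**

- Ring A is numbered as the benzoic acid (C1 carboxyl, C2 and C4 oxygens, C5 ether oxygen, C6 side chain); ring B carries isocoumarin numbering. The target has no stereocentre.
- The aryne precursor carries the silyl group on C4a and the triflate on C8a. Fluoride gives the same C4a–C8a aryne whichever of the two carbons carries silicon. This isomer derives from an ortho-bromophenol that SNAr and Dakin chemistry deliver with full regiocontrol. A silyl group placed between the two oxygen-bearing carbons would need an O-arylation hindered on both partners and would be prone to protodesilylation.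

**Route**

Step 1
Reactants: 1 5-bromo-2,4-dihydroxybenzoic acid
Product: 2 benzyl 2,4-bis(benzyloxy)-5-bromobenzoate
Conditions: BnBr (3.5 equiv), K2CO3, DMF, 60 °C
Reagents that add atoms: benzyl bromide, BrCc1ccccc1
Why: Williamson O-alkylation of both phenoxides and of the carboxylate; warming is needed for the hydrogen-bonded C2 hydroxyl.

Step 2
Reactants: 2 benzyl 2,4-bis(benzyloxy)-5-bromobenzoate
Product: 4 benzyl 2,4-bis(benzyloxy)-5-hydroxybenzoate, via pinacol boronate 3 (not isolated)
Conditions: B2pin2, Pd(dppf)Cl2 (5 mol%), KOAc, dioxane, 90 °C; then 30% H2O2, aq. Na2CO3, THF, 0 °C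
Reagents that add atoms: hydrogen peroxide, OO (oxygen of the new phenol); bis(pinacolato)diboron, CC1(C)OB(OC1(C)C)B1OC(C)(C)C(C)(C)O1 (boron of intermediate 3 only)
Why: Miyaura borylation of the aryl bromide followed by peroxide oxidation (1,2-shift of the aryl group from boron to oxygen) should give the C5 phenol without touching the benzyl groups.

Step 3
Reactants: 5 propargyl alcohol; 6 pentylmagnesium bromide
Product: 7 2-methyleneheptan-1-ol
Conditions: 6 (2.5 equiv), CuI (10 mol%), Et2O, 0 °C to reflux; aq. NH4Cl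
Reagents that add atoms: none
Why: CuI-catalysed carbomagnesiation of the magnesium propargylic alkoxide places the pentyl group on C2 and magnesium on C3 (five-membered chelate), and protonolysis should give the 2-substituted allylic alcohol.

Step 4
Reactants: 4 benzyl 2,4-bis(benzyloxy)-5-hydroxybenzoate; 7 2-methyleneheptan-1-ol
Product: 8 benzyl 2,4-bis(benzyloxy)-5-[(2-methyleneheptyl)oxy]benzoate
Conditions: PPh3, DIAD, THF, 0 °C to rt
Reagents that add atoms: none
Why: Mitsunobu etherification; the phenol displaces the activated primary allylic carbinol by SN2.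

Step 5
Reactants: 8 benzyl 2,4-bis(benzyloxy)-5-[(2-methyleneheptyl)oxy]benzoate
Product: 9 benzyl 2,4-bis(benzyloxy)-5-hydroxy-6-(2-methyleneheptyl)benzoate
Conditions: PhNEt2, 190 °C, argon
Reagents that add atoms: none
Why: Aromatic Claisen rearrangement ([3,3] shift, then tautomerisation); C6 is the only ortho position that bears hydrogen, so the side chain arrives there and the C5 phenol is set free, and the basic solvent suppresses acid-catalysed cyclisation of the phenol onto the alkene.

Step 6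
Reactants: 10 3-bromo-5-fluoroanisole
Product: 11 2-bromo-6-fluoro-4-methoxybenzaldehyde
Conditions: LiN(iPr)2, THF, −78 °C; DMF, −78 °C; H2O
Reagents that add atoms: N,N-dimethylformamide, CN(C)C=O
Why: Directed ortho-metalation: the amide base removes the ring hydrogen flanked by fluorine and bromine (the most acidic site), and the aryllithium, stable at −78 °C, is formylated by DMF.

Step 7
Reactants: 9 benzyl 2,4-bis(benzyloxy)-5-hydroxy-6-(2-methyleneheptyl)benzoate; 11 2-bromo-6-fluoro-4-methoxybenzaldehyde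
Product: 12 benzyl 2,4-bis(benzyloxy)-5-(3-bromo-2-formyl-5-methoxyphenoxy)-6-(2-methyleneheptyl)benzoate
Conditions: K2CO3, DMF, 90 °C
Reagents that add atoms: none
Why: SNAr: the phenoxide adds at the fluorine-bearing carbon ortho to the formyl group (Meisenheimer intermediate) and fluoride leaves, bromide being a far poorer leaving group in addition–elimination.

Step 8
Reactants: 12 benzyl 2,4-bis(benzyloxy)-5-(3-bromo-2-formyl-5-methoxyphenoxy)-6-(2-methyleneheptyl)benzoate
Product: 14 benzyl 2,4-bis(benzyloxy)-5-(3-bromo-2-formyl-5-methoxyphenoxy)-6-(2-oxoheptyl)benzoate, via diol 13 (not isolated)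
Conditions: OsO4 (2 mol%), NaIO4 (4 equiv), 2,6-lutidine, dioxane/H2O, rt
Reagents that add atoms: osmium tetroxide, O=[Os](=O)(=O)=O (catalytic oxygen carrier); sodium periodate, [Na+].[O-]I(=O)(=O)=O (terminal oxidant)
Why: Lemieux–Johnson oxidation: osmylation of the only alkene and periodate glycol cleavage should give the ketone while the aryl aldehyde, aryl bromide and benzyl groups stay inert; the ketone is released only now because a free C5 phenol next to it would close a benzofuran.

Step 9
Reactants: 14 benzyl 2,4-bis(benzyloxy)-5-(3-bromo-2-formyl-5-methoxyphenoxy)-6-(2-oxoheptyl)benzoate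
Product: 16 benzyl 2,4-bis(benzyloxy)-5-(3-bromo-2-hydroxy-5-methoxyphenoxy)-6-(2-oxoheptyl)benzoate, via aryl formate 15 (not isolated)
Conditions: mCPBA, NaHCO3, CH2Cl2, 0 °C to rt; then Et3N (cat.), MeOH, rt
Reagents that add atoms: 3-chloroperbenzoic acid, OOC(=O)c1cccc(Cl)c1
Why: Dakin-type Baeyer–Villiger oxidation: the electron-rich aryl group (para-methoxy, ortho-aryloxy) migrates in the Criegee intermediate to give the formate, which methanolysis cleaves; the dialkyl ketone reacts much more slowly with the unactivated peracid.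

Step 10
Reactants: 16 benzyl 2,4-bis(benzyloxy)-5-(3-bromo-2-hydroxy-5-methoxyphenoxy)-6-(2-oxoheptyl)benzoate
Product: 17 benzyl 2,4-bis(benzyloxy)-5-(3-bromo-2-hydroxy-5-methoxyphenoxy)-6-[(2-pentyl-1,3-dioxolan-2-yl)methyl]benzoate
Conditions: TMSOCH2CH2OTMS, TMSOTf (5 mol%), CH2Cl2, −78 to −20 °C; pyridine, then aq. NaHCO3
Reagents that add atoms: 1,2-bis(trimethylsilyloxy)ethane, C[Si](C)(C)OCCO[Si](C)(C)C
Why: TMSOTf-catalysed silyl-transfer ketalisation at low temperature should protect the ketone without the protic acid and heat that would let its enol lactonise onto the ortho benzyl ester; the ketal keeps this ketone from enolising in steps 11 to 15.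

Step 11
Reactants: 17 benzyl 2,4-bis(benzyloxy)-5-(3-bromo-2-hydroxy-5-methoxyphenoxy)-6-[(2-pentyl-1,3-dioxolan-2-yl)methyl]benzoate
Product: 20 benzyl 2,4-bis(benzyloxy)-5-[5-methoxy-2-(trifluoromethylsulfonyloxy)-3-(trimethylsilyl)phenoxy]-6-[(2-pentyl-1,3-dioxolan-2-yl)methyl]benzoate, via aryl trimethylsilyl ether 18 (not isolated), via lithium silylphenoxide 19 (not isolated)
Conditions: (Me3Si)2NH, THF, 65 °C, evaporate; n-BuLi (1.1 equiv), THF, −100 to −78 °C; Tf2O, −78 °C to rt
Reagents that add atoms: hexamethyldisilazane, C[Si](C)(C)N[Si](C)(C)C; trifluoromethanesulfonic anhydride, FC(F)(F)S(=O)(=O)OS(=O)(=O)C(F)(F)F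
Why: After O-silylation, bromine–lithium exchange at C4a outruns attack on the doubly ortho-substituted ester at −100 °C; the aryllithium takes the silyl group from the neighbouring oxygen (retro-Brook 1,3 O-to-C shift) and the phenoxide is triflated, which is the standard route from ortho-bromophenols to ortho-silylaryl triflates.

Step 12
Reactants: 20 benzyl 2,4-bis(benzyloxy)-5-[5-methoxy-2-(trifluoromethylsulfonyloxy)-3-(trimethylsilyl)phenoxy]-6-[(2-pentyl-1,3-dioxolan-2-yl)methyl]benzoate; 21 diallyl malonate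
Product: 23 benzyl 5-{2-[(allyloxy)carbonyl]-3-[2-(allyloxy)-2-oxoethyl]-5-methoxyphenoxy}-2,4-bis(benzyloxy)-6-[(2-pentyl-1,3-dioxolan-2-yl)methyl]benzoate, via ring B aryne 22 (not isolated)
Conditions: CsF (3 equiv), 21 (2 equiv), MeCN, rt to 60 °C
Reagents that add atoms: none
Why: Fluoride removes the silyl group from C4a and triflate leaves from C8a to give aryne 22; the caesium enolate of the malonate adds to C4a, the carbon remote from the C8 aryloxy group, because the inductively withdrawing oxygen stabilises the aryl anion developing at C8a and distorts the aryne so that C4a is the more electrophilic terminus. The C8a anion then adds to a malonate ester carbonyl (4-exo-trig) to give a benzocyclobutenoxide that fragments with cleavage of the former malonate C–C bond, so that the allyloxycarbonyl group ends on C8a and the carbanion on the C4 carbon is protonated. This is the known fluoride-induced acyl-alkylation of arynes by malonates and beta-keto esters (formal insertion into a C–C sigma bond), which is regioselective for 3-alkoxy and 3,5-dialkoxy arynes. No ring of the target is closed and no stereocentre is formed. The step needs C-addition at C4a and acyl transfer faster than protonation of the C8a anion; the first is secured by the aryloxy group next to the triple bond, the second by the ester carbonyl held beside the anion in the adduct and by the aprotic medium with excess malonate.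

Step 13
Reactants: 23 benzyl 5-{2-[(allyloxy)carbonyl]-3-[2-(allyloxy)-2-oxoethyl]-5-methoxyphenoxy}-2,4-bis(benzyloxy)-6-[(2-pentyl-1,3-dioxolan-2-yl)methyl]benzoate; 24 hexanoyl chloride
Product: 25 benzyl 5-{2-[(allyloxy)carbonyl]-3-[1-(allyloxy)-1,3-dioxooctan-2-yl]-5-methoxyphenoxy}-2,4-bis(benzyloxy)-6-[(2-pentyl-1,3-dioxolan-2-yl)methyl]benzoate (racemic)
Conditions: LiN(SiMe3)2 (2.2 equiv), THF, −78 °C; 24 (1.1 equiv), −78 to 0 °C; aq. NH4Cl
Reagents that add atoms: none
Why: Claisen-type C-acylation of the lithium enolate of the arylacetate (the C4 methylene is the only acidic CH in 23); the second equivalent of base deprotonates the more acidic beta-keto ester product and so prevents proton exchange and double acylation.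

Step 14
Reactants: 25 benzyl 5-{2-[(allyloxy)carbonyl]-3-[1-(allyloxy)-1,3-dioxooctan-2-yl]-5-methoxyphenoxy}-2,4-bis(benzyloxy)-6-[(2-pentyl-1,3-dioxolan-2-yl)methyl]benzoate
Product: 27 2-{4,6-bis(benzyloxy)-3-[(benzyloxy)carbonyl]-2-[(2-pentyl-1,3-dioxolan-2-yl)methyl]phenoxy}-4-methoxy-6-(2-oxoheptyl)benzoic acid, via keto diacid 26 (not isolated)
Conditions: Pd(PPh3)4 (5 mol%), morpholine (5 equiv), THF, rt to 40 °C; aq. citric acid work-up
Reagents that add atoms: none
Why: Tsuji–Trost deallylation: zerovalent palladium ionises both allyl esters and morpholine traps the allyl groups to give diacid 26, whose beta-keto acid loses CO2 to leave the C4 methylene ketone, while benzyl esters and ethers are untouched.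

Step 15
Reactants: 27 2-{4,6-bis(benzyloxy)-3-[(benzyloxy)carbonyl]-2-[(2-pentyl-1,3-dioxolan-2-yl)methyl]phenoxy}-4-methoxy-6-(2-oxoheptyl)benzoic acid
Product: 28 benzyl 2,4-bis(benzyloxy)-5-[(6-methoxy-1-oxo-3-pentyl-1H-isochromen-8-yl)oxy]-6-[(2-pentyl-1,3-dioxolan-2-yl)methyl]benzoate
Conditions: Ac2O, NaOAc, 80 °C
Reagents that add atoms: none
Why: Enol-lactonisation: the mixed anhydride of the acid is attacked by the enol oxygen of the benzylic ketone to close the six-membered pyranone, the classical cyclodehydration of 2-(2-oxoalkyl)benzoic acids to 3-alkylisocoumarins; buffered anhydride leaves the dioxolane intact.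

Step 16
Reactants: 28 benzyl 2,4-bis(benzyloxy)-5-[(6-methoxy-1-oxo-3-pentyl-1H-isochromen-8-yl)oxy]-6-[(2-pentyl-1,3-dioxolan-2-yl)methyl]benzoate
Product: 29 benzyl 2,4-bis(benzyloxy)-5-[(6-methoxy-1-oxo-3-pentyl-1H-isochromen-8-yl)oxy]-6-(2-oxoheptyl)benzoate
Conditions: 1 M HCl, THF, rt
Reagents that add atoms: water, O
Why: Acid-catalysed ketal hydrolysis through the oxocarbenium ion; dilute acid at room temperature should leave the enol lactone, the benzyl ester and the benzyl ethers, and the acid is kept esterified so that the freed ketone does not lactonise.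

Step 17
Reactants: 29 benzyl 2,4-bis(benzyloxy)-5-[(6-methoxy-1-oxo-3-pentyl-1H-isochromen-8-yl)oxy]-6-(2-oxoheptyl)benzoate
Product: 30 beta-collatolic acid (2,4-dihydroxy-5-[(6-methoxy-1-oxo-3-pentyl-1H-isochromen-8-yl)oxy]-6-(2-oxoheptyl)benzoic acid)
Conditions: H2 (1 atm), Pd/C (10%), EtOAc, rt, stopped after uptake of 3 equiv
Reagents that add atoms: none
Why: Hydrogenolysis of the two benzyl ethers and the benzyl ester on palladium under neutral conditions should be much faster than hydrogenation of the trisubstituted, aryl-conjugated C3=C4 enol-lactone bond of ring B.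

**Compound list**

1 | 5-bromo-2,4-dihydroxybenzoic acid | OC(=O)c1cc(Br)c(O)cc1O | starting material
2 | benzyl 2,4-bis(benzyloxy)-5-bromobenzoate | O=C(OCc1ccccc1)c1cc(Br)c(OCc2ccccc2)cc1OCc1ccccc1 | intermediate
3 | benzyl 2,4-bis(benzyloxy)-5-(4,4,5,5-tetramethyl-1,3,2-dioxaborolan-2-yl)benzoate (not isolated) | O=C(OCc1ccccc1)c1cc(B2OC(C)(C)C(C)(C)O2)c(OCc2ccccc2)cc1OCc1ccccc1 | intermediate
4 | benzyl 2,4-bis(benzyloxy)-5-hydroxybenzoate | O=C(OCc1ccccc1)c1cc(O)c(OCc2ccccc2)cc1OCc1ccccc1 | intermediate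
5 | propargyl alcohol | C#CCO | starting material
6 | pentylmagnesium bromide | CCCCC[Mg]Br | starting material
7 | 2-methyleneheptan-1-ol | C=C(CCCCC)CO | intermediate
8 | benzyl 2,4-bis(benzyloxy)-5-[(2-methyleneheptyl)oxy]benzoate | C=C(CCCCC)COc1cc(C(=O)OCc2ccccc2)c(OCc2ccccc2)cc1OCc1ccccc1 | intermediate
9 | benzyl 2,4-bis(benzyloxy)-5-hydroxy-6-(2-methyleneheptyl)benzoate | C=C(CCCCC)Cc1c(O)c(OCc2ccccc2)cc(OCc2ccccc2)c1C(=O)OCc1ccccc1 | intermediate
10 | 3-bromo-5-fluoroanisole | COc1cc(F)cc(Br)c1 | starting material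
11 | 2-bromo-6-fluoro-4-methoxybenzaldehyde | COc1cc(F)c(C=O)c(Br)c1 | intermediate
12 | benzyl 2,4-bis(benzyloxy)-5-(3-bromo-2-formyl-5-methoxyphenoxy)-6-(2-methyleneheptyl)benzoate | COc1cc(Br)c(C=O)c(Oc2c(CC(=C)CCCCC)c(C(=O)OCc3ccccc3)c(OCc3ccccc3)cc2OCc2ccccc2)c1 | intermediate
13 | benzyl 2,4-bis(benzyloxy)-5-(3-bromo-2-formyl-5-methoxyphenoxy)-6-[2-hydroxy-2-(hydroxymethyl)heptyl]benzoate (racemic, not isolated) | COc1cc(Br)c(C=O)c(Oc2c(CC(O)(CO)CCCCC)c(C(=O)OCc3ccccc3)c(OCc3ccccc3)cc2OCc2ccccc2)c1 | intermediate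
14 | benzyl 2,4-bis(benzyloxy)-5-(3-bromo-2-formyl-5-methoxyphenoxy)-6-(2-oxoheptyl)benzoate | COc1cc(Br)c(C=O)c(Oc2c(CC(=O)CCCCC)c(C(=O)OCc3ccccc3)c(OCc3ccccc3)cc2OCc2ccccc2)c1 | intermediate
15 | benzyl 2,4-bis(benzyloxy)-5-[3-bromo-2-(formyloxy)-5-methoxyphenoxy]-6-(2-oxoheptyl)benzoate (not isolated) | COc1cc(Br)c(OC=O)c(Oc2c(CC(=O)CCCCC)c(C(=O)OCc3ccccc3)c(OCc3ccccc3)cc2OCc2ccccc2)c1 | intermediate
16 | benzyl 2,4-bis(benzyloxy)-5-(3-bromo-2-hydroxy-5-methoxyphenoxy)-6-(2-oxoheptyl)benzoate | COc1cc(Br)c(O)c(Oc2c(CC(=O)CCCCC)c(C(=O)OCc3ccccc3)c(OCc3ccccc3)cc2OCc2ccccc2)c1 | intermediate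
17 | benzyl 2,4-bis(benzyloxy)-5-(3-bromo-2-hydroxy-5-methoxyphenoxy)-6-[(2-pentyl-1,3-dioxolan-2-yl)methyl]benzoate | COc1cc(Br)c(O)c(Oc2c(CC3(CCCCC)OCCO3)c(C(=O)OCc3ccccc3)c(OCc3ccccc3)cc2OCc2ccccc2)c1 | intermediate
18 | benzyl 2,4-bis(benzyloxy)-5-[3-bromo-5-methoxy-2-(trimethylsilyloxy)phenoxy]-6-[(2-pentyl-1,3-dioxolan-2-yl)methyl]benzoate (not isolated) | COc1cc(Br)c(O[Si](C)(C)C)c(Oc2c(CC3(CCCCC)OCCO3)c(C(=O)OCc3ccccc3)c(OCc3ccccc3)cc2OCc2ccccc2)c1 | intermediate
19 | lithium phenoxide of benzyl 2,4-bis(benzyloxy)-5-[2-hydroxy-5-methoxy-3-(trimethylsilyl)phenoxy]-6-[(2-pentyl-1,3-dioxolan-2-yl)methyl]benzoate (not isolated) | [Li+].COc1cc([Si](C)(C)C)c([O-])c(Oc2c(CC3(CCCCC)OCCO3)c(C(=O)OCc3ccccc3)c(OCc3ccccc3)cc2OCc2ccccc2)c1 | intermediate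
20 | benzyl 2,4-bis(benzyloxy)-5-[5-methoxy-2-(trifluoromethylsulfonyloxy)-3-(trimethylsilyl)phenoxy]-6-[(2-pentyl-1,3-dioxolan-2-yl)methyl]benzoate (aryne precursor) | COc1cc([Si](C)(C)C)c(OS(=O)(=O)C(F)(F)F)c(Oc2c(CC3(CCCCC)OCCO3)c(C(=O)OCc3ccccc3)c(OCc3ccccc3)cc2OCc2ccccc2)c1 | intermediate
21 | diallyl malonate | C=CCOC(=O)CC(=O)OCC=C | starting material
22 | ring B aryne, triple bond between C4a and C8a: benzyl 2,4-bis(benzyloxy)-5-[(2,3-didehydro-5-methoxyphenyl)oxy]-6-[(2-pentyl-1,3-dioxolan-2-yl)methyl]benzoate (not isolated) | COC1=CC#CC(Oc2c(CC3(CCCCC)OCCO3)c(C(=O)OCc3ccccc3)c(OCc3ccccc3)cc2OCc2ccccc2)=C1 | intermediate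
23 | benzyl 5-{2-[(allyloxy)carbonyl]-3-[2-(allyloxy)-2-oxoethyl]-5-methoxyphenoxy}-2,4-bis(benzyloxy)-6-[(2-pentyl-1,3-dioxolan-2-yl)methyl]benzoate (diallyl homophthalate of ring B) | C=CCOC(=O)Cc1cc(OC)cc(Oc2c(CC3(CCCCC)OCCO3)c(C(=O)OCc3ccccc3)c(OCc3ccccc3)cc2OCc2ccccc2)c1C(=O)OCC=C | intermediate
24 | hexanoyl chloride | CCCCCC(Cl)=O | starting material
25 | benzyl 5-{2-[(allyloxy)carbonyl]-3-[1-(allyloxy)-1,3-dioxooctan-2-yl]-5-methoxyphenoxy}-2,4-bis(benzyloxy)-6-[(2-pentyl-1,3-dioxolan-2-yl)methyl]benzoate (racemic) | C=CCOC(=O)C(C(=O)CCCCC)c1cc(OC)cc(Oc2c(CC3(CCCCC)OCCO3)c(C(=O)OCc3ccccc3)c(OCc3ccccc3)cc2OCc2ccccc2)c1C(=O)OCC=C | intermediate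
26 | 2-{4,6-bis(benzyloxy)-3-[(benzyloxy)carbonyl]-2-[(2-pentyl-1,3-dioxolan-2-yl)methyl]phenoxy}-6-(1-carboxy-2-oxoheptyl)-4-methoxybenzoic acid (keto diacid; racemic, not isolated) | CCCCCC(=O)C(C(=O)O)c1cc(OC)cc(Oc2c(CC3(CCCCC)OCCO3)c(C(=O)OCc3ccccc3)c(OCc3ccccc3)cc2OCc2ccccc2)c1C(=O)O | intermediate
27 | 2-{4,6-bis(benzyloxy)-3-[(benzyloxy)carbonyl]-2-[(2-pentyl-1,3-dioxolan-2-yl)methyl]phenoxy}-4-methoxy-6-(2-oxoheptyl)benzoic acid | CCCCCC(=O)Cc1cc(OC)cc(Oc2c(CC3(CCCCC)OCCO3)c(C(=O)OCc3ccccc3)c(OCc3ccccc3)cc2OCc2ccccc2)c1C(=O)O | intermediate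
28 | benzyl 2,4-bis(benzyloxy)-5-[(6-methoxy-1-oxo-3-pentyl-1H-isochromen-8-yl)oxy]-6-[(2-pentyl-1,3-dioxolan-2-yl)methyl]benzoate | CCCCCc1cc2cc(OC)cc(Oc3c(CC4(CCCCC)OCCO4)c(C(=O)OCc4ccccc4)c(OCc4ccccc4)cc3OCc3ccccc3)c2c(=O)o1 | intermediate
29 | benzyl 2,4-bis(benzyloxy)-5-[(6-methoxy-1-oxo-3-pentyl-1H-isochromen-8-yl)oxy]-6-(2-oxoheptyl)benzoate | CCCCCC(=O)Cc1c(Oc2cc(OC)cc3cc(CCCCC)oc(=O)c23)c(OCc2ccccc2)cc(OCc2ccccc2)c1C(=O)OCc1ccccc1 | intermediate
30 | beta-collatolic acid | CCCCCC(=O)Cc1c(Oc2cc(OC)cc3cc(CCCCC)oc(=O)c23)c(O)cc(O)c1C(=O)O | target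

**Step count**

Total: 17 steps. Longest linear sequence: 15 steps (steps 1, 2, 4, 5, 7 to 17, from 5-bromo-2,4-dihydroxybenzoic acid).

**Steps most likely to fail, with fallbacks**

1. Step 12 (key step). What may go wrong: protonation of the C8a aryl anion before acyl transfer (plain alpha-arylation of the malonate), interception of the aryne by the neighbouring benzyloxy oxygen of ring A, or a second arylation of the product at its acidic methylene. Fallback without an aryne: it sets out from bromo aldehyde 14, in which C8a already carries a one-carbon group and C4a a bromine. Sonogashira coupling with hept-1-yne (Pd(PPh3)2Cl2, CuI, Et3N, DMF, 70 °C) should give benzyl 2,4-bis(benzyloxy)-5-[2-formyl-3-(hept-1-yn-1-yl)-5-methoxyphenoxy]-6-(2-oxoheptyl)benzoate F1. Pinnick oxidation (NaClO2, NaH2PO4, 2-methylbut-2-ene, t-BuOH/H2O) should give the 2-(hept-1-yn-1-yl)benzoic acid F2. Acid-catalysed 6-endo-dig lactonisation (TfOH, 5 mol%, CH2Cl2, 0 °C) should close the pyranone with the pentyl group on C3 and come back to the route at 29, which goes on to step 17.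

2. Step 11. What may go wrong: attack of butyllithium on the benzyl ester or benzylic deprotonation in competition with bromine–lithium exchange, or an incomplete oxygen-to-carbon silyl shift. Fallback: it sets out from 17 and replaces the organolithium by a palladium-catalysed C–Si coupling. Silylation of the aryl bromide with hexamethyldisilane (Pd2(dba)3, 2-(di-tert-butylphosphino)biphenyl, KF, DMPU/H2O, 100 °C; the phenol may be carried as its silyl ether 18 and freed on work-up) should give benzyl 2,4-bis(benzyloxy)-5-[2-hydroxy-5-methoxy-3-(trimethylsilyl)phenoxy]-6-[(2-pentyl-1,3-dioxolan-2-yl)methyl]benzoate F3. Triflation (Tf2O, pyridine, CH2Cl2, 0 °C) should then return to the route at 20.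

3. Step 17. What may go wrong: hydrogenation of the C3=C4 enol-lactone bond of ring B alongside the debenzylation. Fallback: it sets out from 29 and uses Lewis-acid debenzylation in place of hydrogen. BCl3 with pentamethylbenzene as benzyl-cation scavenger (CH2Cl2, −78 °C) should cleave the two aryl benzyl ethers and the benzyl ester and leave the alkene and the non-chelated C6 methyl ether. It comes back at 30 and makes no new compound (F0).

**Further compounds**

F1 | step 12 | benzyl 2,4-bis(benzyloxy)-5-[2-formyl-3-(hept-1-yn-1-yl)-5-methoxyphenoxy]-6-(2-oxoheptyl)benzoate | CCCCCC#Cc1cc(OC)cc(Oc2c(CC(=O)CCCCC)c(C(=O)OCc3ccccc3)c(OCc3ccccc3)cc2OCc2ccccc2)c1C=O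
F2 | step 12 | 2-{4,6-bis(benzyloxy)-3-[(benzyloxy)carbonyl]-2-(2-oxoheptyl)phenoxy}-6-(hept-1-yn-1-yl)-4-methoxybenzoic acid | CCCCCC#Cc1cc(OC)cc(Oc2c(CC(=O)CCCCC)c(C(=O)OCc3ccccc3)c(OCc3ccccc3)cc2OCc2ccccc2)c1C(=O)O
F3 | step 11 | benzyl 2,4-bis(benzyloxy)-5-[2-hydroxy-5-methoxy-3-(trimethylsilyl)phenoxy]-6-[(2-pentyl-1,3-dioxolan-2-yl)methyl]benzoate | COc1cc([Si](C)(C)C)c(O)c(Oc2c(CC3(CCCCC)OCCO3)c(C(=O)OCc3ccccc3)c(OCc3ccccc3)cc2OCc2ccccc2)c1
F0 | step 17 | none | none
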